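## Structural features

The target 19 is an 18-membered macrocycle built from four benzene rings, here called ring A (the dihydroxy ring), ring B (the para-linked ring), ring C (the monohydroxy ring) and ring D (the meta-linked ring). Going round the ring the connections are A–O–B, B–CH(OH)–CH2–C, C–O–D and D–CH2–CH2–A: two diaryl ether oxygens, one hydroxylated two-carbon bridge and one saturated two-carbon bridge. Ring A carries three contiguous oxygens (aryloxy at C3, hydroxyl at C4 and C5, the bridge at C1), and ring C has its ether oxygen at C2 flanked by the benzylic CH2 at C1 and a hydroxyl at C3. The only stereocenter is the (S)-carbinol carbon attached to ring B; it has no stereogenic neighbour, so it must be set by a reagent and not by the substrate. Two groups are fragile: the benzylic alcohol para to the ring B ether oxygen (ionization in acid, dehydration to a stilbene, hydrogenolysis) and the ring A catechol (air oxidation once it is a free anion). The real difficulty is to close the large ring and then free four hydroxyl groups without acid, hydrogen or oxidant, and to form each diaryl ether at one defined oxygen of a polyoxygenated ring. The key step uses the CH2–CH2 link between C1 of ring A and C3 of ring D, the part of the ring farthest from the carbinol: a vinyl group on ring A is hydroborated and the primary alkylborane is joined to the bromine-bearing carbon of ring D, so the bridge arrives saturated.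

## Logic of the disconnections

19 ⇐ 18. The four O–Si bonds are cut. The catechol and the benzylic carbinol tolerate neither acid nor hydrogenolysis nor oxidizing base, so all four hydroxyl groups are unveiled last with buffered fluoride. Nothing is gained in skeleton; the demand is that the silyl groups survive everything from 13 onward and leave together near neutrality.

18 ⇐ 16 (through 17). The bond between C3 of ring D and the adjacent CH2 of the ethano bridge is cut. This bond is remote from the stereocenter, and an sp3–sp2 coupling delivers the bridge saturated, so no alkene has to be reduced near the carbinol. The macrocycle opens to a linear chain of four rings ending in a vinyl group on ring A and a bromide on ring D. The forward step needs a hydroboration that touches only the alkene, ring closure in preference to chain growth, and a base mild enough for aryl silyl ethers.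

16 ⇐ 15 ⇐ 14. The O–Si bond at the carbinol and then the C–H bond at the stereocenter are cut, leading back to an aryl benzyl ketone. The stereocenter is set on an open-chain ketone, where a transfer-hydrogenation catalyst distinguishes the aryl flank from the CH2 flank. The reduction must leave the alkene and the bromide alone.

14 ⇐ 13. The vinyl C=C bond is traced to a formyl group. The aldehyde is needed earlier as a robust one-carbon handle, since a styrene would not survive ether cleavage with a Lewis acid. The ylide must take the aldehyde and not the enolizable ketone.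

13 ⇐ 12 ⇐ 11. Three O–Si bonds are exchanged for three O–CH3 bonds. Methyl ethers survive the base-mediated ether formations and the organolithium step; silyl ethers would not. The exchange is placed where no carbinol and no alkene exist yet. The Lewis acid must cleave three alkyl–oxygen bonds and leave both diaryl ethers.

11 ⇐ 5 + 8 (through 9 and 10). The bond between the carbonyl carbon and the ring C benzylic CH2 is cut, in the form of an enamine C=C bond. The molecule falls into two halves of similar size, rings A/B and rings C/D. A palladium-catalysed ketone arylation at this bond would have to choose between a ring C halide and the ring D bromide; an olefination needs no such choice. The carbanion of 5 must be formed completely before 8 is added, and the enamine and the acetal must hydrolyse in the same work-up.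

5 ⇐ 4 ⇐ 2 + 3, and 2 ⇐ 1. The C–P and C–N bonds at the ring B benzylic carbon are cut, then the bond from the ring A ether oxygen to ring B, then the acetal C–O bonds. The ether is formed para to a formyl group on a non-enolizable partner, and the ring A oxygen pattern is bought ready-made in 1. The ring A formyl group must be masked so that only the ring B formyl group reacts.

8 ⇐ 6 + 7. The bond from C2 of ring C to the ether oxygen is cut. The crowded ether is made by displacement of a fluoride ortho to a formyl group, where crowding matters little, and the ring D bromide is a spectator in the absence of a transition metal. The fluoride must be displaced despite the neighbouring methoxy group.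

## Other disconnections considered

Alternative 1: The cut is the ring A carbon–oxygen bond of the A–O–B ether, with ring A taken back to the cyclohexane-1,3-dione oxidation level. In the forward step the ring B phenoxide of the seco chloro enone A1 adds to the chlorine-bearing carbon of the 3-chloro-2-methoxycyclohexenone under K2CO3 and chloride leaves, giving the macrocyclic enone A2.
- In its favour: no transition metal is needed, and a vinylogous acid chloride is far more electrophilic than an unactivated aryl halide, so the C–O bond should form at moderate temperature. The three ring A oxygens are differentiated by construction (carbonyl, enol methyl ether, aryl ether). On this point alternative 1 is better than the chosen plan, which buys the pattern as a partly methylated pyrogallol and unmasks it with BBr3.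
- Against it: A2 is not at the oxidation level of 19. Ring A must still be dehydrogenated, two methyl ethers cleaved and the ring B ketone reduced enantioselectively, all on the macrocycle. The dehydrogenation must spare the equally oxidizable CH2 next to that ketone. The same acidic CH2 can form an enolate under carbonate and compete with the weakly nucleophilic para-acyl phenoxide. The stereocenter would be set last on a conformationally restricted ring ketone, where catalyst control is less predictable than on open-chain 14.
- Comparison: both plans close the same ring, alternative 1 at a heteroatom bond next to the future catechol, the chosen plan at a C–C bond remote from every sensitive group. The polar addition–elimination is operationally simpler than a palladium cycle, which counts for alternative 1. On step economy the chosen plan needs one step after ring closure and alternative 1 at least three.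

Alternative 2: The cut is the bond between ring B and the carbinol carbon. In the forward step the seco iodo aldehyde A3 is treated with CrCl2, catalytic NiCl2 and a chiral oxazoline sulfonamide ligand; the arylchromium species adds to the aldehyde and gives the macrocyclic carbinol A4.
- In its favour: ring and stereocenter are formed in one operation. The chosen plan spends separate steps on ketone formation, transfer hydrogenation and silylation, so on step count after fragment assembly alternative 2 is the better plan. The organochromium nucleophile is non-basic and tolerates silyl ethers, and the carbinol emerges free.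
- Against it: A3 is an arylacetaldehyde with acidic α-hydrogens, prone to enolization, self-condensation and air oxidation; it would have to be generated at the last moment on a large intermediate. Ligand-controlled additions of this type are best established for alkenyl and allyl halides with aliphatic aldehydes. Here the ligand would have to override the facial bias of a folding 18-membered transition state. If selectivity fell short, the only remedy would be oxidation and re-reduction on the macrocycle.
- Comparison: alternative 2 closes the ring at the most fragile atom of the molecule, the chosen plan on the opposite side. Stereocontrol in the chosen plan rests on hydride transfer to an open-chain aryl ketone, a setting with broad precedent. Both plans end with a single fluoride deprotection, so they are equal there.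

Alternative 3: The cut is the bond from the ring C ether oxygen to ring D, traced back to an aryl ester. In the forward step zerovalent nickel from Ni(cod)2 with 3,4-bis(dicyclohexylphosphino)thiophene inserts into the acyl–oxygen bond of the 19-membered lactone A5, carbon monoxide is lost and C–O reductive elimination gives the 18-membered macrocycle A6.
- In its favour: the ring is first closed as an aryl ester by macrolactonization, one of the most dependable macrocyclizations. The crowded ring C ether is then formed intramolecularly. A6 needs only one fluoride step to reach 19, the same as 18.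
- Against it: decarbonylative ether formation is established mainly for esters of azine carboxylic acids, where the ring nitrogen assists. The plain benzoate of A5 lacks that help and would need temperatures near 150 °C. Four silyl ethers, one of them benzylic, and the other aryl–oxygen bonds would be exposed to zerovalent nickel at that temperature. The contraction from 19 to 18 atoms builds strain in the product-forming step, and the nickel aryl phenoxide can lose its partner instead of closing. Ring D would need a carboxyl group and ring C a free phenol beside three protected ones.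
- Comparison: the ether-forming mechanism of alternative 3 is the least precedented for this substrate class, whereas the alkylborane coupling of the chosen plan has macrocyclic precedent. Alternative 3 needs two ring-forming operations where the chosen plan needs one. The two plans are equal in the final deprotection.

Key step: step 11

Assumption: compounds 1, 3, 6 and 7 are bought; 1 (5-hydroxyveratraldehyde) already carries the ring A oxygen pattern with the future ether oxygen free.

## Route

Step 1
Reactants: 1 3-hydroxy-4,5-dimethoxybenzaldehyde
Product: 2 5-(1,3-dioxolan-2-yl)-2,3-dimethoxyphenol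
Conditions: HOCH2CH2OH, p-TsOH (cat.), toluene, reflux, Dean–Stark
Reagents that add atoms: ethylene glycol, OCCO
Why: Acid-catalysed acetalization with azeotropic removal of water; the free phenol does not interfere, and masking the ring A formyl group leaves the ring B formyl group as the only aldehyde in steps 2 and 3.

Step 2
Reactants: 2 5-(1,3-dioxolan-2-yl)-2,3-dimethoxyphenol, 3 4-fluorobenzaldehyde
Product: 4 4-[5-(1,3-dioxolan-2-yl)-2,3-dimethoxyphenoxy]benzaldehyde
Conditions: K2CO3, DMF, 110 °C
Reagents that add atoms: none
Why: Nucleophilic aromatic substitution: the phenoxide of 2 displaces fluoride para to the formyl group through a Meisenheimer adduct. Neither partner is enolizable and the dioxolane is stable to carbonate.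

Step 3
Reactants: 4 4-[5-(1,3-dioxolan-2-yl)-2,3-dimethoxyphenoxy]benzaldehyde
Product: 5 diethyl {[4-[5-(1,3-dioxolan-2-yl)-2,3-dimethoxyphenoxy]phenyl](morpholin-4-yl)methyl}phosphonate (racemic)
Conditions: morpholine, HP(O)(OEt)2, toluene, 4 Å MS, 80 °C
Reagents that add atoms: morpholine, C1COCCN1; diethyl phosphite, CCO[PH](=O)OCC
Why: Kabachnik–Fields condensation: the iminium ion from the aldehyde and the secondary amine is trapped by the phosphite, and the basic medium leaves the dioxolane intact. The new stereocenter is irrelevant because it becomes sp2 in step 5.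

Step 4
Reactants: 6 2-fluoro-3-methoxybenzaldehyde, 7 3-bromophenol
Product: 8 2-(3-bromophenoxy)-3-methoxybenzaldehyde
Conditions: K2CO3, DMF, 120 °C
Reagents that add atoms: none
Why: Nucleophilic aromatic substitution ortho to a formyl group, which builds the doubly flanked ring C ether on an activated fluoride. The aryl bromide is inert because no transition metal is present.

Step 5
Reactants: 5 diethyl {[4-[5-(1,3-dioxolan-2-yl)-2,3-dimethoxyphenoxy]phenyl](morpholin-4-yl)methyl}phosphonate, 8 2-(3-bromophenoxy)-3-methoxybenzaldehyde
Product: 11 3-[4-[2-[2-(3-bromophenoxy)-3-methoxyphenyl]acetyl]phenoxy]-4,5-dimethoxybenzaldehyde, via lithiated phosphonate 9 (not isolated), via morpholine enamine 10 (not isolated)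
Conditions: n-BuLi, THF, −78 °C; then 8, −78 °C → rt; then 2 M HCl, THF, rt
Reagents that add atoms: water, O
Why: Horner–Wadsworth–Emmons olefination with an α-aminophosphonate as acyl anion equivalent: carbanion 9 adds to aldehyde 8, loss of diethyl phosphate gives enamine 10, and aqueous acid hydrolyses the enamine to the aryl benzyl ketone and the dioxolane to the aldehyde. The butyllithium is consumed by 5 before 8 is added, so the ring D bromide is not exchanged.

Step 6
Reactants: 11 3-[4-[2-[2-(3-bromophenoxy)-3-methoxyphenyl]acetyl]phenoxy]-4,5-dimethoxybenzaldehyde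
Product: 12 3-[4-[2-[2-(3-bromophenoxy)-3-hydroxyphenyl]acetyl]phenoxy]-4,5-dihydroxybenzaldehyde
Conditions: BBr3, CH2Cl2, −78 → 0 °C; then ice, aq. NaHCO3
Reagents that add atoms: none
Why: Lewis-acid ether cleavage: boron binds each methoxy oxygen and bromide removes the methyl group by SN2; the diaryl ethers offer no sp3 carbon and stay, and the carbonyl groups are only complexed and return on hydrolysis. The ring C hydroxyl is meta to the CH2CO chain, so no benzofuran can form.

Step 7
Reactants: 12 3-[4-[2-[2-(3-bromophenoxy)-3-hydroxyphenyl]acetyl]phenoxy]-4,5-dihydroxybenzaldehyde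
Product: 13 3-[4-[2-[2-(3-bromophenoxy)-3-(triisopropylsilyloxy)phenyl]acetyl]phenoxy]-4,5-bis(triisopropylsilyloxy)benzaldehyde
Conditions: TIPSCl, imidazole, DMAP (cat.), DMF, rt → 40 °C, argon
Reagents that add atoms: triisopropylsilyl chloride, CC(C)[Si](Cl)(C(C)C)C(C)C
Why: Silylation of three phenols; the most acidic, central ring A hydroxyl (para to the formyl group) should react first while its neighbour is still free, so the crowded vicinal pair is built in the easier order. Silyl chloride with imidazole does not enolize the ketone.

Step 8
Reactants: 13 3-[4-[2-[2-(3-bromophenoxy)-3-(triisopropylsilyloxy)phenyl]acetyl]phenoxy]-4,5-bis(triisopropylsilyloxy)benzaldehyde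
Product: 14 2-[2-(3-bromophenoxy)-3-(triisopropylsilyloxy)phenyl]-1-[4-[5-ethenyl-2,3-bis(triisopropylsilyloxy)phenoxy]phenyl]ethan-1-one
Conditions: Ph3PCH3Br, KN(SiMe3)2, THF, 0 °C; then 13, −78 → 0 °C (2.5 equiv ylide)
Reagents that add atoms: methyltriphenylphosphonium bromide, C[P+](c1ccccc1)(c1ccccc1)c1ccccc1.[Br-]
Why: Wittig methylenation; the aldehyde reacts at low temperature, while the acidic aryl benzyl ketone is converted by the excess ylide into its enolate, which is inert to olefination and returns the ketone on quench.

Step 9
Reactants: 14 2-[2-(3-bromophenoxy)-3-(triisopropylsilyloxy)phenyl]-1-[4-[5-ethenyl-2,3-bis(triisopropylsilyloxy)phenoxy]phenyl]ethan-1-one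
Product: 15 (1S)-2-[2-(3-bromophenoxy)-3-(triisopropylsilyloxy)phenyl]-1-[4-[5-ethenyl-2,3-bis(triisopropylsilyloxy)phenoxy]phenyl]ethan-1-ol
Conditions: RuCl(p-cymene)[(S,S)-TsDPEN] (2 mol%), HCO2H/Et3N (5:2), DMF, 30 °C
Reagents that add atoms: none
Why: Noyori–Ikariya asymmetric transfer hydrogenation: hydride from ruthenium and a proton from the ligand NH are delivered in a six-membered outer-sphere transition state. The carbonyl-bound aryl ring interacts with the η6-arene, so the (S,S)-ligand should give the (S)-alcohol, in the same sense as acetophenone gives (S)-1-phenylethanol with CH2Ar in place of CH3. The catalyst does not reduce the alkene or the aryl bromide.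

Step 10
Reactants: 15 (1S)-2-[2-(3-bromophenoxy)-3-(triisopropylsilyloxy)phenyl]-1-[4-[5-ethenyl-2,3-bis(triisopropylsilyloxy)phenoxy]phenyl]ethan-1-ol
Product: 16 (S)-seco styrene aryl bromide, the tert-butyldimethylsilyl ether of 15
Conditions: TBSOTf, 2,6-lutidine, CH2Cl2, −78 → 0 °C
Reagents that add atoms: tert-butyldimethylsilyl trifluoromethanesulfonate, CC(C)(C)[Si](C)(C)OS(=O)(=O)C(F)(F)F
Why: O-silylation of the secondary benzylic alcohol with a silyl triflate and a hindered base; the C–O bond is not touched, so the configuration is retained. Low temperature and excess base prevent ionization of the para-aryloxy benzylic position.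

Step 11
Reactants: 16 (S)-seco styrene aryl bromide, the tert-butyldimethylsilyl ether of 15
Product: 18 (S)-macrocycle carrying three triisopropylsilyl ethers (ring A C4 and C5, ring C C3) and the tert-butyldimethylsilyl ether at the carbinol, via alkylborane 17 (not isolated)
Conditions: 9-BBN (0.5 M in THF), THF, 0 °C → rt; then syringe pump (10 h) into Pd(dppf)Cl2 (15 mol%), AsPh3 (15 mol%), K3PO4 (3 M aq.), THF/DMF, 50 °C, final 2 mM
Reagents that add atoms: none
Why: 9-BBN adds across the vinyl group of 16 in a four-centre syn addition with boron on the terminal carbon, giving 17; no other group in 16 reacts with a dialkylborane. Zerovalent palladium, formed from Pd(dppf)Cl2, inserts into the ring D C–Br bond, the base-activated borane transfers its primary alkyl group to divalent palladium, and reductive elimination forms the CH2–aryl bond. The closest known reaction type is the B-alkyl Suzuki–Miyaura macrocyclization of alkene-derived 9-BBN boranes with aryl or alkenyl halides. The 18-membered ring closes end to end, by intramolecular transmetalation to a 19-membered palladacycle followed by C(sp3)–C(sp2) reductive elimination. No stereocenter is formed, and the (S)-carbinol carbon is remote from the reacting ends and untouched. Ring closure must win over chain growth; slow addition of 17 into the catalyst at high dilution secures this, helped by the two bent diaryl ether hinges. The wide bite angle of dppf speeds reductive elimination over β-hydride elimination, and the unhindered, electronically neutral ring D bromide undergoes oxidative addition readily. K3PO4 is chosen over stronger or more nucleophilic bases to spare the aryl silyl ethers.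

Step 12
Reactants: 18 (S)-macrocycle carrying three triisopropylsilyl ethers and one tert-butyldimethylsilyl ether
Product: 19 target CNP0356934.1, the (S)-macrocyclic carbinol with free hydroxyl groups at C4 and C5 of ring A and at C3 of ring C
Conditions: Bu4NF, AcOH (1:1), THF, 0 °C → rt, argon
Reagents that add atoms: none
Why: Fluoride-driven desilylation (strong Si–F bond) releases the three phenols and the carbinol. Acetic acid protonates each phenoxide as it forms, so the catechol is not left as an oxidizable anion and the carbinol meets neither strong acid nor strong base; the configuration is untouched.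

## Compound list

1 | 3-hydroxy-4,5-dimethoxybenzaldehyde | O=Cc1cc(O)c(OC)c(OC)c1 | starting material
2 | 5-(1,3-dioxolan-2-yl)-2,3-dimethoxyphenol | COc1cc(C2OCCO2)cc(O)c1OC | intermediate
3 | 4-fluorobenzaldehyde | O=Cc1ccc(F)cc1 | starting material
4 | 4-[5-(1,3-dioxolan-2-yl)-2,3-dimethoxyphenoxy]benzaldehyde | O=Cc1ccc(Oc2cc(C3OCCO3)cc(OC)c2OC)cc1 | intermediate
5 | diethyl {[4-[5-(1,3-dioxolan-2-yl)-2,3-dimethoxyphenoxy]phenyl](morpholin-4-yl)methyl}phosphonate (racemic) | CCOP(=O)(OCC)C(N1CCOCC1)c1ccc(Oc2cc(C3OCCO3)cc(OC)c2OC)cc1 | intermediate
6 | 2-fluoro-3-methoxybenzaldehyde | COc1cccc(C=O)c1F | starting material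
7 | 3-bromophenol | Oc1cccc(Br)c1 | starting material
8 | 2-(3-bromophenoxy)-3-methoxybenzaldehyde | COc1cccc(C=O)c1Oc1cccc(Br)c1 | intermediate
9 | lithiated phosphonate, the α-lithio derivative of 5 | CCOP(=O)(OCC)[C-](N1CCOCC1)c1ccc(Oc2cc(C3OCCO3)cc(OC)c2OC)cc1.[Li+] | intermediate (not isolated)
10 | morpholine enamine, 4-{2-[2-(3-bromophenoxy)-3-methoxyphenyl]-1-[4-[5-(1,3-dioxolan-2-yl)-2,3-dimethoxyphenoxy]phenyl]ethenyl}morpholine (E/Z mixture) | COc1cccc(C=C(N2CCOCC2)c2ccc(Oc3cc(C4OCCO4)cc(OC)c3OC)cc2)c1Oc1cccc(Br)c1 | intermediate (not isolated)
11 | 3-[4-[2-[2-(3-bromophenoxy)-3-methoxyphenyl]acetyl]phenoxy]-4,5-dimethoxybenzaldehyde | O=Cc1cc(OC)c(OC)c(c1)Oc1ccc(cc1)C(=O)Cc1cccc(OC)c1Oc1cccc(Br)c1 | intermediate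
12 | 3-[4-[2-[2-(3-bromophenoxy)-3-hydroxyphenyl]acetyl]phenoxy]-4,5-dihydroxybenzaldehyde | O=Cc1cc(O)c(O)c(c1)Oc1ccc(cc1)C(=O)Cc1cccc(O)c1Oc1cccc(Br)c1 | intermediate
13 | 3-[4-[2-[2-(3-bromophenoxy)-3-(triisopropylsilyloxy)phenyl]acetyl]phenoxy]-4,5-bis(triisopropylsilyloxy)benzaldehyde | O=Cc1cc(O[Si](C(C)C)(C(C)C)C(C)C)c(O[Si](C(C)C)(C(C)C)C(C)C)c(c1)Oc1ccc(cc1)C(=O)Cc1cccc(O[Si](C(C)C)(C(C)C)C(C)C)c1Oc1cccc(Br)c1 | intermediate
14 | 2-[2-(3-bromophenoxy)-3-(triisopropylsilyloxy)phenyl]-1-[4-[5-ethenyl-2,3-bis(triisopropylsilyloxy)phenoxy]phenyl]ethan-1-one | C=Cc1cc(O[Si](C(C)C)(C(C)C)C(C)C)c(O[Si](C(C)C)(C(C)C)C(C)C)c(c1)Oc1ccc(cc1)C(=O)Cc1cccc(O[Si](C(C)C)(C(C)C)C(C)C)c1Oc1cccc(Br)c1 | intermediate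
15 | (1S)-2-[2-(3-bromophenoxy)-3-(triisopropylsilyloxy)phenyl]-1-[4-[5-ethenyl-2,3-bis(triisopropylsilyloxy)phenoxy]phenyl]ethan-1-ol | C=Cc1cc(O[Si](C(C)C)(C(C)C)C(C)C)c(O[Si](C(C)C)(C(C)C)C(C)C)c(c1)Oc1ccc(cc1)[C@@H](O)Cc1cccc(O[Si](C(C)C)(C(C)C)C(C)C)c1Oc1cccc(Br)c1 | intermediate
16 | (S)-seco styrene aryl bromide, the tert-butyldimethylsilyl ether of 15 | C=Cc1cc(O[Si](C(C)C)(C(C)C)C(C)C)c(O[Si](C(C)C)(C(C)C)C(C)C)c(c1)Oc1ccc(cc1)[C@@H](O[Si](C)(C)C(C)(C)C)Cc1cccc(O[Si](C(C)C)(C(C)C)C(C)C)c1Oc1cccc(Br)c1 | intermediate
17 | alkylborane, B-(2-arylethyl)-9-borabicyclo[3.3.1]nonane from 16 | C1CCC2CCCC1B2CCc1cc(O[Si](C(C)C)(C(C)C)C(C)C)c(O[Si](C(C)C)(C(C)C)C(C)C)c(c1)Oc1ccc(cc1)[C@@H](O[Si](C)(C)C(C)(C)C)Cc1cccc(O[Si](C(C)C)(C(C)C)C(C)C)c1Oc1cccc(Br)c1 | intermediate (not isolated)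
18 | (S)-macrocycle with three triisopropylsilyl ethers and one tert-butyldimethylsilyl ether | CC(C)[Si](C(C)C)(C(C)C)Oc1cc2cc(c1O[Si](C(C)C)(C(C)C)C(C)C)Oc1ccc(cc1)[C@@H](O[Si](C)(C)C(C)(C)C)Cc1cccc(O[Si](C(C)C)(C(C)C)C(C)C)c1Oc1cccc(c1)CC2 | intermediate
19 | CNP0356934.1, (S)-macrocyclic carbinol with free hydroxyl groups on rings A and C | Oc1cc2cc(c1O)Oc1ccc(cc1)[C@@H](O)Cc1cccc(O)c1Oc1cccc(c1)CC2 | target

## Step count and least certain steps

Total: 12 steps. Longest linear sequence: 11 steps (steps 1–3 and 5–12, from 1); step 4 supplies the second fragment.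

Step 11 (key step). Chain growth between two molecules may outrun ring closure. The alkylpalladium intermediate may lose a β-hydrogen or the borane may be protonated, and aqueous base may strip aryl silyl groups at 50 °C. The fallback sets out from 16 and returns at 18. An intramolecular Mizoroki–Heck reaction (Pd(OAc)2, P(o-tol)3, Et3N, DMF, 100 °C, high dilution) joins the terminal alkene carbon to ring D and closes the same ring as the macrocyclic stilbene F1. Diimide, generated from 2-nitrobenzenesulfonyl hydrazide and Et3N, then saturates the C=C bond without any risk of hydrogenolysis at the benzylic silyl ether and gives 18.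

Step 5. The hindered carbanion may add sluggishly, and the adduct may stall at the β-oxido phosphonate stage or revert instead of losing phosphate. The fallback sets out from 8 and 4 and returns at 11, replacing the olefination by a carbonyl addition. NaBH4 reduces 8 to the benzylic alcohol F2, and PBr3 gives the benzylic bromide F3. Zinc dust with LiCl in THF gives the benzylzinc bromide F4 without touching the aryl bromide. F4 adds to aldehyde 4 to give the racemic carbinol acetal F5, Dess–Martin periodinane oxidizes it to the ketone acetal F6, and 2 M HCl in THF removes the dioxolane to give 11.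

Step 6. The Lewis acid may activate the formyl group toward attack by an electron-rich ring, or promote cyclodehydration of the ketone onto the neighbouring aryloxy ring, before all three methyl groups are gone. The fallback sets out from 11 and returns at 13, masking both carbonyl groups first. Ethane-1,2-dithiol with BF3·OEt2 gives the bis(dithiolane) F7, BBr3 then gives the bis(dithiolane) triol F8, and TIPSCl with imidazole gives the tris-silyl bis(dithiolane) F9. MeI with CaCO3 in aqueous MeCN releases both carbonyl groups to give 13.

Step 8. The basic ylide may be consumed by enolization faster than it olefinates, or attack the ketone or the silyl ether para to the formyl group. The fallback sets out from 13 and returns at 14 through a Peterson olefination. TMSCH2MgCl with CeCl3 in THF at −78 °C, a weakly basic reagent, adds to the aldehyde only and gives the β-hydroxysilane F10. A catalytic amount of p-TsOH in CH2Cl2 at 0 °C then eliminates trimethylsilanol to give 14.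

Step 12. Slow cleavage of the secondary benzylic silyl ether may force long exposure of the freed catechol to fluoride, with oxidation of the catechol or elimination at the carbinol as the result. The fallback sets out from 15 and returns at 19 with a more labile group on the carbinol. TESOTf with 2,6-lutidine gives the triethylsilyl ether F11. Hydroboration gives the alkylborane F12, and ring closure as in step 11 gives the triethylsilyl macrocycle F13. Bu4NF buffered with AcOH should then clear all four silyl groups at 0 °C and give 19.

## Further compounds

F1 | step 11 | (S)-macrocyclic stilbene with CH=CH between ring A and ring D, three triisopropylsilyl ethers and one tert-butyldimethylsilyl ether, alkene geometry left open because either isomer gives 18 | CC(C)[Si](C(C)C)(C(C)C)Oc1cc2cc(c1O[Si](C(C)C)(C(C)C)C(C)C)Oc1ccc(cc1)[C@@H](O[Si](C)(C)C(C)(C)C)Cc1cccc(O[Si](C(C)C)(C(C)C)C(C)C)c1Oc1cccc(c1)C=C2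
F2 | step 5 | [2-(3-bromophenoxy)-3-methoxyphenyl]methanol | COc1cccc(CO)c1Oc1cccc(Br)c1
F3 | step 5 | 1-(bromomethyl)-2-(3-bromophenoxy)-3-methoxybenzene | COc1cccc(CBr)c1Oc1cccc(Br)c1
F4 | step 5 | [2-(3-bromophenoxy)-3-methoxybenzyl]zinc bromide | COc1cccc(C[Zn]Br)c1Oc1cccc(Br)c1
F5 | step 5 | rac-2-[2-(3-bromophenoxy)-3-methoxyphenyl]-1-[4-[5-(1,3-dioxolan-2-yl)-2,3-dimethoxyphenoxy]phenyl]ethan-1-ol | COc1cccc(CC(O)c2ccc(Oc3cc(C4OCCO4)cc(OC)c3OC)cc2)c1Oc1cccc(Br)c1
F6 | step 5 | 2-[2-(3-bromophenoxy)-3-methoxyphenyl]-1-[4-[5-(1,3-dioxolan-2-yl)-2,3-dimethoxyphenoxy]phenyl]ethan-1-one | COc1cccc(CC(=O)c2ccc(Oc3cc(C4OCCO4)cc(OC)c3OC)cc2)c1Oc1cccc(Br)c1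
F7 | step 6 | bis(1,3-dithiolane) of 11, at the ketone and the aldehyde carbon | COc1cccc(CC2(SCCS2)c2ccc(Oc3cc(C4SCCS4)cc(OC)c3OC)cc2)c1Oc1cccc(Br)c1
F8 | step 6 | bis(1,3-dithiolane) of 12 | Oc1cccc(CC2(SCCS2)c2ccc(Oc3cc(C4SCCS4)cc(O)c3O)cc2)c1Oc1cccc(Br)c1
F9 | step 6 | bis(1,3-dithiolane) of 13 | CC(C)[Si](C(C)C)(C(C)C)Oc1cccc(CC2(SCCS2)c2ccc(Oc3cc(C4SCCS4)cc(O[Si](C(C)C)(C(C)C)C(C)C)c3O[Si](C(C)C)(C(C)C)C(C)C)cc2)c1Oc1cccc(Br)c1
F10 | step 8 | β-hydroxysilane, 1-hydroxy-2-(trimethylsilyl)ethyl in place of the formyl group of 13 (racemic at the new carbinol) | C[Si](C)(C)CC(O)c1cc(O[Si](C(C)C)(C(C)C)C(C)C)c(O[Si](C(C)C)(C(C)C)C(C)C)c(c1)Oc1ccc(cc1)C(=O)Cc1cccc(O[Si](C(C)C)(C(C)C)C(C)C)c1Oc1cccc(Br)c1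
F11 | step 12 | (S)-triethylsilyl ether of 15 | C=Cc1cc(O[Si](C(C)C)(C(C)C)C(C)C)c(O[Si](C(C)C)(C(C)C)C(C)C)c(c1)Oc1ccc(cc1)[C@@H](O[Si](CC)(CC)CC)Cc1cccc(O[Si](C(C)C)(C(C)C)C(C)C)c1Oc1cccc(Br)c1
F12 | step 12 | alkylborane from F11 and 9-BBN | C1CCC2CCCC1B2CCc1cc(O[Si](C(C)C)(C(C)C)C(C)C)c(O[Si](C(C)C)(C(C)C)C(C)C)c(c1)Oc1ccc(cc1)[C@@H](O[Si](CC)(CC)CC)Cc1cccc(O[Si](C(C)C)(C(C)C)C(C)C)c1Oc1cccc(Br)c1
F13 | step 12 | (S)-macrocycle with three triisopropylsilyl ethers and a triethylsilyl ether at the carbinol | CC(C)[Si](C(C)C)(C(C)C)Oc1cc2cc(c1O[Si](C(C)C)(C(C)C)C(C)C)Oc1ccc(cc1)[C@@H](O[Si](CC)(CC)CC)Cc1cccc(O[Si](C(C)C)(C(C)C)C(C)C)c1Oc1cccc(c1)CC2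
A1 | alternative 1 | seco chloro enone, 3-chloro-5-{2-[3-[2-[2-(4-hydroxyphenyl)-2-oxoethyl]-6-methoxyphenoxy]phenyl]ethyl}-2-methoxycyclohex-2-en-1-one | O=C1CC(CCc2cccc(Oc3c(CC(=O)c4ccc(O)cc4)cccc3OC)c2)CC(Cl)=C1OC
A2 | alternative 1 | macrocyclic 3-aryloxy-2-methoxycyclohexenone (racemic at the ring A sp3 carbon) | O=C1CC2CC(=C1OC)Oc1ccc(cc1)C(=O)Cc1cccc(OC)c1Oc1cccc(c1)CC2
A3 | alternative 2 | seco iodo aldehyde, tris-TBS ether, with the iodide on ring B and the arylacetaldehyde on ring C | O=CCc1cccc(O[Si](C)(C)C(C)(C)C)c1Oc1cccc(CCc2cc(O[Si](C)(C)C(C)(C)C)c(O[Si](C)(C)C(C)(C)C)c(Oc3ccc(I)cc3)c2)c1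
A4 | alternative 2 | (S)-macrocyclic carbinol, tris-TBS ether | CC(C)(C)[Si](C)(C)Oc1cc2cc(c1O[Si](C)(C)C(C)(C)C)Oc1ccc(cc1)[C@@H](O)Cc1cccc(O[Si](C)(C)C(C)(C)C)c1Oc1cccc(c1)CC2
A5 | alternative 3 | (S)-19-membered lactone, tetrakis-TBS ether, ring C oxygen acylated by the ring D carboxyl group | CC(C)(C)[Si](C)(C)Oc1cc2cc(c1O[Si](C)(C)C(C)(C)C)Oc1ccc(cc1)[C@@H](O[Si](C)(C)C(C)(C)C)Cc1cccc(O[Si](C)(C)C(C)(C)C)c1OC(=O)c1cccc(c1)CC2
A6 | alternative 3 | (S)-18-membered macrocycle, tetrakis-TBS ether | CC(C)(C)[Si](C)(C)Oc1cc2cc(c1O[Si](C)(C)C(C)(C)C)Oc1ccc(cc1)[C@@H](O[Si](C)(C)C(C)(C)C)Cc1cccc(O[Si](C)(C)C(C)(C)C)c1Oc1cccc(c1)CC2
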